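**Plan**

- The target is (R)-1-[2,4-dihydroxy-3-(3-methylbut-2-enyl)phenyl]-3-(3,4-dihydroxyphenyl)-2-hydroxypropan-1-one, with ring A numbered C1' (acyl-bearing carbon) to C6'. Retrosynthesis takes ring A back to a 4-acylcyclohexane-1,3-dione, cuts C1'–C6' and C3'–C4' of that ring, and then cuts the bond between C1' and the side-chain carbonyl.
- The enabling feature is that C1', C2' (with its oxygen), C3' and the prenyl group on C3' together are the carbon chain of 6-methylhept-5-en-2-one (methyl = C1', carbonyl = C2', α-methylene = C3'). C4' (with its oxygen), C5' and C6' are the three carbons of an acrylate. Once the side-chain acyl group sits on C1', that carbon is the acidic centre of a 1,3-diketone and C3' is the unhindered enolisable position for ring closure.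
- Forward, (R)-danshensu is converted to a protected Weinreb amide, which acylates the kinetic enolate of the heptenone to give the 1,3-diketone. Michael–Claisen annulation with methyl acrylate then builds ring A, the only ring made (ring B comes with danshensu).
- Selenenylation and selenoxide elimination aromatise ring A, and methanolic acid frees the remaining three hydroxyls.
- The single stereocentre (R) is bought with danshensu. Its C–O bond is never broken, and a bulky silyl ether keeps its α-hydrogen from being removed.

Key step: step 6

Remark: (R)-danshensu, the natural enantiomer, is assumed to be bought as the free acid; its configuration is the R configuration that the target requires, so no stereocentre has to be created.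

**Route**

Step 1
Reactants: 1 (R)-3-(3,4-dihydroxyphenyl)-2-hydroxypropanoic acid (danshensu)
Product: 2 methyl (R)-3-(3,4-dihydroxyphenyl)-2-hydroxypropanoate
Conditions: MeOH, H2SO4 (cat.), reflux, N2
Reagents that add atoms: methanol, CO
Why: Fischer esterification in a large excess of methanol converts only the carboxylic acid, since the catechol and the secondary alcohol are not etherified under these conditions and the carbinol carbon is not touched, so the R configuration of 1 is retained.

Step 2
Reactants: 2 methyl (R)-3-(3,4-dihydroxyphenyl)-2-hydroxypropanoate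
Product: 3 methyl (R)-3-[3,4-bis(methoxymethoxy)phenyl]-2-hydroxypropanoate
Conditions: MOMCl (2.5 equiv), K2CO3, acetone, 0 °C → rt
Reagents that add atoms: chloromethyl methyl ether, COCCl
Why: Williamson-type O-alkylation of phenols: K2CO3 deprotonates only the two catechol hydroxyls, which displace chloride from the α-chloro ether, while the much less acidic secondary alcohol stays free for the next step.

Step 3
Reactants: 3 methyl (R)-3-[3,4-bis(methoxymethoxy)phenyl]-2-hydroxypropanoate
Product: 4 methyl (R)-3-[3,4-bis(methoxymethoxy)phenyl]-2-(tert-butyldimethylsilyloxy)propanoate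
Conditions: TBSCl, imidazole, DMF, rt
Reagents that add atoms: tert-butyldimethylsilyl chloride, CC(C)(C)[Si](C)(C)Cl
Why: Imidazole-promoted silylation of a secondary alcohol with a silyl chloride is routine for α-hydroxy esters and places a bulky, non-chelating group on the carbinol oxygen without involving the stereocentre.

Step 4
Reactants: 4 methyl (R)-3-[3,4-bis(methoxymethoxy)phenyl]-2-(tert-butyldimethylsilyloxy)propanoate
Product: 5 (R)-3-[3,4-bis(methoxymethoxy)phenyl]-2-(tert-butyldimethylsilyloxy)-N-methoxy-N-methylpropanamide
Conditions: MeNH(OMe)·HCl, iPrMgCl, THF, −20 → 0 °C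
Reagents that add atoms: N,O-dimethylhydroxylamine hydrochloride, Cl.CNOC
Why: Ester aminolysis by the magnesium amide of N,O-dimethylhydroxylamine (direct ester-to-Weinreb-amide conversion) runs at low temperature through a stable magnesium chelate and is established for α-silyloxy esters without loss of configuration.

Step 5
Reactants: 5 (R)-3-[3,4-bis(methoxymethoxy)phenyl]-2-(tert-butyldimethylsilyloxy)-N-methoxy-N-methylpropanamide; 6 6-methylhept-5-en-2-one
Product: 9 (R)-1-[3,4-bis(methoxymethoxy)phenyl]-2-(tert-butyldimethylsilyloxy)-9-methyldec-8-ene-3,5-dione, via lithium enolate 7 (not isolated), via tetrahedral lithium adduct 8 (not isolated)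
Conditions: 6 (2.2 equiv), LiN(iPr)2 (2.2 equiv), THF, −78 °C; then 5, −78 → −20 °C; aq. NH4Cl
Reagents that add atoms: none
Why: Crossed Claisen-type C-acylation of a kinetic ketone enolate with a Weinreb amide: LiN(iPr)2 at −78 °C removes a proton from the methyl group of 6 (the future C1'), and the chelated adduct 8 does not collapse before work-up, so the 1,3-diketone is released only after the enolate is quenched and neither over-addition nor deprotonation at the carbinol carbon is expected.

Step 6
Reactants: 9 (R)-1-[3,4-bis(methoxymethoxy)phenyl]-2-(tert-butyldimethylsilyloxy)-9-methyldec-8-ene-3,5-dione; 10 methyl acrylate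
Product: 12 4-[(R)-3-[3,4-bis(methoxymethoxy)phenyl]-2-(tert-butyldimethylsilyloxy)propanoyl]-2-(3-methylbut-2-enyl)cyclohexane-1,3-dione, via Michael adduct 11 (not isolated)
Conditions: 10 (1.1 equiv), KOtBu (0.1 equiv), THF, 0 °C → rt; then KOtBu (2.5 equiv), 0 °C → rt; cold 0.5 M HCl to pH 4
Reagents that add atoms: none
Why: With a catalytic amount of KOtBu only C1' of 9, the methylene between the two carbonyls, is deprotonated, and this stabilised enolate adds to the β-carbon of 10 to form C1'–C6' and the adduct 11; the excess base added afterwards generates, in equilibrium, the enolate at the homoprenyl methylene C3', which attacks the ester carbonyl C4' and expels methoxide to form C3'–C4'. The closest known reaction type is the Michael–Claisen annulation of 1,3-dicarbonyl compounds with α,β-unsaturated esters, which gives 4-acyl- or 4-alkoxycarbonylcyclohexane-1,3-diones. Ring A closes as a six-membered carbocycle in the 6-(enolendo)-exo-trig mode, the C2'–C3' enolate attacking an ester carbonyl whose C=O bond lies outside the new ring. The two sp3 centres that appear at C1' and C3' are enolisable, are taken as the mixture and become aromatic carbons later, so no new stereocentre has to be controlled and the only configured carbon, the silyloxy carbinol, is a spectator. The step needs Michael addition at C1' only, closure through C3' instead of the carbinol carbon on the other side of the diketone, and no proton exchange at that carbinol: the acidity gap secures the first, and the bulky tert-butyldimethylsilyloxy and benzyl groups make the methine the slowest acid, so that its enolate, which both the wrong closure and epimerisation would need, is hardly populated. Closure through C3' moreover ends in the vinylogous-acid enolate of the ring dione, a sink that the alternative ring with a quaternary carbon between its carbonyls lacks, and this pulls the reversible steps towards 12.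

Step 7
Reactants: 12 4-[(R)-3-[3,4-bis(methoxymethoxy)phenyl]-2-(tert-butyldimethylsilyloxy)propanoyl]-2-(3-methylbut-2-enyl)cyclohexane-1,3-dione
Product: 14 4-[(R)-3-[3,4-bis(methoxymethoxy)phenyl]-2-(tert-butyldimethylsilyloxy)propanoyl]-2-(3-methylbut-2-enyl)-4-(phenylselanyl)cyclohexane-1,3-dione, via dilithium dianion 13 (not isolated)
Conditions: LiN(iPr)2 (2.2 equiv), THF, −78 °C; PhSeBr (1.0 equiv), −78 °C; aq. NH4Cl
Reagents that add atoms: phenylselenenyl bromide, Br[Se]c1ccccc1
Why: α-Selenenylation of an enolate: two equivalents of base remove first the vinylogous-acid proton at C3' and then the proton at C1' next to the side-chain ketone, and the dianion 13 meets the selenium electrophile at its more basic carbon C1' (selenium placed on C3' would be passed on to C1' by selenophilic exchange, leaving the stable ring-dione enolate), while the hindered silyloxy methine is the slowest acid in the molecule at −78 °C.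

Step 8
Reactants: 14 4-[(R)-3-[3,4-bis(methoxymethoxy)phenyl]-2-(tert-butyldimethylsilyloxy)propanoyl]-2-(3-methylbut-2-enyl)-4-(phenylselanyl)cyclohexane-1,3-dione
Product: 16 (R)-3-[3,4-bis(methoxymethoxy)phenyl]-2-(tert-butyldimethylsilyloxy)-1-[2,4-dihydroxy-3-(3-methylbut-2-enyl)phenyl]propan-1-one, via selenoxide 15 (not isolated)
Conditions: mCPBA (1.05 equiv), CH2Cl2, −78 °C; then iPr2NH (2 equiv), −78 °C → rt
Reagents that add atoms: none
Why: Selenoxide syn-elimination: the peracid oxidises selenium at −78 °C much faster than the trisubstituted double bond, selenoxide 15 can reach a hydrogen only on C6' because its other two neighbours are carbonyl carbons, and the cyclohexenedione so formed is a keto tautomer of the resorcinol and should enolise at once to aromatic ring A, the amine taking up the selenenic acid before it can add to the prenyl group or to C5'.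

Step 9
Reactants: 16 (R)-3-[3,4-bis(methoxymethoxy)phenyl]-2-(tert-butyldimethylsilyloxy)-1-[2,4-dihydroxy-3-(3-methylbut-2-enyl)phenyl]propan-1-one
Product: 17 (R)-1-[2,4-dihydroxy-3-(3-methylbut-2-enyl)phenyl]-3-(3,4-dihydroxyphenyl)-2-hydroxypropan-1-one
Conditions: HCl (0.5 M in MeOH), 0 °C → rt
Reagents that add atoms: none
Why: Acid-catalysed acetal exchange of the two aryl methoxymethyl ethers and methanolysis of the silyl ether free the remaining three hydroxyls in one operation; dilute acid without heating is chosen so that the 3-methylbut-2-enyl group flanked by two phenols does not cyclise to a chroman, and since no bond to the carbinol carbon is broken and the ketone is not enolised towards it, the R configuration is kept.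

**Compound list**

1 | (R)-3-(3,4-dihydroxyphenyl)-2-hydroxypropanoic acid (danshensu) | OC(=O)[C@H](O)Cc1ccc(O)c(O)c1 | starting material
2 | methyl (R)-3-(3,4-dihydroxyphenyl)-2-hydroxypropanoate | COC(=O)[C@H](O)Cc1ccc(O)c(O)c1 | intermediate
3 | methyl (R)-3-[3,4-bis(methoxymethoxy)phenyl]-2-hydroxypropanoate | COC(=O)[C@H](O)Cc1ccc(OCOC)c(OCOC)c1 | intermediate
4 | methyl (R)-3-[3,4-bis(methoxymethoxy)phenyl]-2-(tert-butyldimethylsilyloxy)propanoate | COC(=O)[C@H](O[Si](C)(C)C(C)(C)C)Cc1ccc(OCOC)c(OCOC)c1 | intermediate
5 | (R)-3-[3,4-bis(methoxymethoxy)phenyl]-2-(tert-butyldimethylsilyloxy)-N-methoxy-N-methylpropanamide | CON(C)C(=O)[C@H](O[Si](C)(C)C(C)(C)C)Cc1ccc(OCOC)c(OCOC)c1 | intermediate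
6 | 6-methylhept-5-en-2-one | CC(C)=CCCC(C)=O | starting material
7 | lithium 6-methylhepta-1,5-dien-2-olate (kinetic enolate of 6; not isolated) | [Li+].[O-]C(=C)CCC=C(C)C | intermediate
8 | lithium salt of the tetrahedral adduct of 7 and 5, (2R)-1-[3,4-bis(methoxymethoxy)phenyl]-2-(tert-butyldimethylsilyloxy)-3-[methoxy(methyl)amino]-9-methyl-5-oxodec-8-en-3-olate (not isolated) | [Li+].CC(C)=CCCC(=O)CC([O-])(N(C)OC)[C@H](O[Si](C)(C)C(C)(C)C)Cc1ccc(OCOC)c(OCOC)c1 | intermediate
9 | (R)-1-[3,4-bis(methoxymethoxy)phenyl]-2-(tert-butyldimethylsilyloxy)-9-methyldec-8-ene-3,5-dione | CC(C)=CCCC(=O)CC(=O)[C@H](O[Si](C)(C)C(C)(C)C)Cc1ccc(OCOC)c(OCOC)c1 | intermediate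
10 | methyl acrylate | C=CC(=O)OC | starting material
11 | methyl 4-[(R)-3-[3,4-bis(methoxymethoxy)phenyl]-2-(tert-butyldimethylsilyloxy)propanoyl]-9-methyl-5-oxodec-8-enoate (Michael adduct, C4 epimers; not isolated) | COC(=O)CCC(C(=O)CCC=C(C)C)C(=O)[C@H](O[Si](C)(C)C(C)(C)C)Cc1ccc(OCOC)c(OCOC)c1 | intermediate
12 | 4-[(R)-3-[3,4-bis(methoxymethoxy)phenyl]-2-(tert-butyldimethylsilyloxy)propanoyl]-2-(3-methylbut-2-enyl)cyclohexane-1,3-dione (ring epimers and enol forms) | O=C1CCC(C(=O)[C@H](O[Si](C)(C)C(C)(C)C)Cc2ccc(OCOC)c(OCOC)c2)C(=O)C1CC=C(C)C | intermediate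
13 | dilithium dianion of 12 (ring enolate across C3'–C4' and side-chain enolate at C1'; not isolated) | [Li+].[Li+].[O-]C1=C(CC=C(C)C)C(=O)C(=C([O-])[C@H](O[Si](C)(C)C(C)(C)C)Cc2ccc(OCOC)c(OCOC)c2)CC1 | intermediate
14 | 4-[(R)-3-[3,4-bis(methoxymethoxy)phenyl]-2-(tert-butyldimethylsilyloxy)propanoyl]-2-(3-methylbut-2-enyl)-4-(phenylselanyl)cyclohexane-1,3-dione | O=C1CCC([Se]c2ccccc2)(C(=O)[C@H](O[Si](C)(C)C(C)(C)C)Cc3ccc(OCOC)c(OCOC)c3)C(=O)C1CC=C(C)C | intermediate
15 | selenoxide of 14, 4-(phenylseleninyl) compound (not isolated) | O=C1CCC([Se](=O)c2ccccc2)(C(=O)[C@H](O[Si](C)(C)C(C)(C)C)Cc3ccc(OCOC)c(OCOC)c3)C(=O)C1CC=C(C)C | intermediate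
16 | (R)-3-[3,4-bis(methoxymethoxy)phenyl]-2-(tert-butyldimethylsilyloxy)-1-[2,4-dihydroxy-3-(3-methylbut-2-enyl)phenyl]propan-1-one | CC(C)=CCc1c(O)ccc(C(=O)[C@H](O[Si](C)(C)C(C)(C)C)Cc2ccc(OCOC)c(OCOC)c2)c1O | intermediate
17 | (R)-1-[2,4-dihydroxy-3-(3-methylbut-2-enyl)phenyl]-3-(3,4-dihydroxyphenyl)-2-hydroxypropan-1-one | CC(C)=CCc1c(O)ccc(C(=O)[C@H](O)Cc2ccc(O)c(O)c2)c1O | target

**Step count and risks**

Total steps: 9. Longest linear sequence: 9 steps, from 1 to 17.

The three steps most likely to fail are steps 6, 8 and 5.

Step 6. The ring closure may stall, because the base is held by the stabilised C1' enolate of 11 and the C3' enolate is then too scarce. The carbinol proton may also be exchanged during long exposure to KOtBu. The fallback sets out from 5 and comes back at 12; it makes the ring first and attaches the side chain last. Commercial cyclohexane-1,3-dione (O=C1CCCC(=O)C1) would be C-alkylated with 1-bromo-3-methylbut-2-ene (aqueous KOH, 0 °C → rt) to 2-(3-methylbut-2-enyl)cyclohexane-1,3-dione F1. LiN(iPr)2 (2.2 equiv, THF, −78 → −30 °C) would convert it into its dilithium dianion F2, whose carbanion at C4 (the future C1') should add to Weinreb amide 5. Work-up would give 12, and steps 7 to 9 follow unchanged.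

Step 8. The peracid, or the selenium electrophiles released during elimination, may attack the prenyl double bond or C5' of the nascent resorcinol. Selenium may also be lost from 14 before it is oxidised. The fallback sets out from 12 and comes back at 16, replacing steps 7 and 8 by a one-pot dehydrogenation that needs neither an oxidant nor selenium. Dianion 13, made as in step 7, would be treated at −78 °C with N-tert-butylbenzenesulfinimidoyl chloride (CC(C)(C)N=S(Cl)c1ccccc1). The enolate carbon C1' should attack sulfur to give the C1' sulfilimine F3. On warming, its nitrogen would remove a hydrogen from C6' in a five-membered syn-elimination, releasing the inert sulfenamide and, after tautomerisation, 16.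

Step 5. The hindered, α-branched amide may be acylated too slowly by the ketone enolate, which would then decay by proton transfer and self-aldol reaction. The fallback sets out from 5 and comes back at 9 by aldol addition and oxidation. iBu2AlH (THF, −78 °C) would reduce 5 to (R)-3-[3,4-bis(methoxymethoxy)phenyl]-2-(tert-butyldimethylsilyloxy)propanal F4. Lithium enolate 7 would add to it at −78 °C to give (2R)-1-[3,4-bis(methoxymethoxy)phenyl]-2-(tert-butyldimethylsilyloxy)-3-hydroxy-9-methyldec-8-en-5-one F5 as a mixture of C3 epimers. The mixture does not matter, because Dess–Martin periodinane (NaHCO3, CH2Cl2) should oxidise both epimers to diketone 9.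

Further compounds
F1 | step 6 | 2-(3-methylbut-2-enyl)cyclohexane-1,3-dione | CC(C)=CCC1C(=O)CCCC1=O
F2 | step 6 | dilithium dianion of F1 | [Li+].[Li+].[O-]C1=C(CC=C(C)C)C([O-])=CCC1
F3 | step 8 | 4-(N-tert-butyl-S-phenylsulfilimidoyl) derivative of 12 (sulfilimine at C1') | O=C1CCC(S(=NC(C)(C)C)c2ccccc2)(C(=O)[C@H](O[Si](C)(C)C(C)(C)C)Cc3ccc(OCOC)c(OCOC)c3)C(=O)C1CC=C(C)C
F4 | step 5 | (R)-3-[3,4-bis(methoxymethoxy)phenyl]-2-(tert-butyldimethylsilyloxy)propanal | O=C[C@H](O[Si](C)(C)C(C)(C)C)Cc1ccc(OCOC)c(OCOC)c1
F5 | step 5 | (2R)-1-[3,4-bis(methoxymethoxy)phenyl]-2-(tert-butyldimethylsilyloxy)-3-hydroxy-9-methyldec-8-en-5-one (both C3 epimers) | CC(C)=CCCC(=O)CC(O)[C@H](O[Si](C)(C)C(C)(C)C)Cc1ccc(OCOC)c(OCOC)c1
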